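## Analysis of the target

The target 30 is a cis-clerodane: a cis-fused decalin whose ring A (C1–C5, C10) is a cross-conjugated diosphenol (C1=C2 with the enol hydroxyl on C2, C3 ketone, exocyclic C4=C18 methylene). Ring B (C5–C10) carries C19 on C5, an acetoxy group on C7, C17 on C8 and, on C9, C20 and the C11–C16 chain ending in an (E)-3-methylbut-2-enoic acid (C13=C14, C15). Five stereocentres sit on ring B, (5S,7S,8S,9R,10R), two of them quaternary (C5, C9) and both adjacent to the ring-fusion carbon C10. C19 and H10 are cis; C20 lies on the opposite face and is cis to C17; the C7 acetate is cis to C19 and trans to C17. In the favoured chair of ring B, C17, the acetate, the side chain and C19 are therefore equatorial, and only C20 and the C5–C4 bond are axial, on the same face. The sensitive groups are the α-methylene ketone (a Michael acceptor), the diosphenol (acidic, easily oxidised), the secondary acetate and H10, which is γ to the C3 ketone. The difficulty lies in the two quaternary carbons flanking the ring fusion, the dense and differentiated oxidation of C1–C4, and a C7 oxygen that must be equatorial although hydride can reach C7 only from the face that gives the axial alcohol. The plan rests on one feature: C1–C4 with oxygen on C2 and C3, a methyl-bearing C5 and a C10–H are the six ring carbons of quinone 17, so a [4+2] cycloaddition across its C5=C10 bond forms ring B and sets C5, C10 and C9 at once.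

## Retrosynthetic reasoning

**30 ⇒ 28 (O–CH3 at C2).** The free diosphenol would not survive the oxidations that raise C15 to the acid, so it is uncovered last from its methyl enol ether 28. That methyl is one of the two methoxy groups the quinone brings, so no protecting-group step is spent. The forward step must remove one methyl next to a carbonyl without touching the acetate or the exocyclic enone; chelation of a Lewis acid between O2 and O3 is the handle.

**28 ⇒ 27 ⇒ 26 ⇒ 25 (oxidation level of C15, acetate).** The acid is traced through aldehyde 27 to the allylic alcohol of 25, and the acetate of 27 to the free 7-hydroxyl of 26. C15 travels as a silyl ether because an enoate would not survive the reductions and the carbonyl methylenation earlier in the route. Acetylation is placed after the allylic oxidation, when the 7-hydroxyl is the only hydroxyl left.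

**25 ⇒ 23 (C1–O cut, C3–OCH3 turned into C3=O).** Ring A of 25 is the product of a reductive 1,3-carbonyl transposition: ionisation of the C1 carbinol of 23, pushed by the C3 methoxy group, and hydration at C3. This puts the ketone on C3 and the alkene at C1=C2 while C2 keeps its oxygen. The same acidic step can free the C15 hydroxyl.

**23 ⇒ 22 ⇒ 20 (C7–H and C8–H).** The equatorial 7-hydroxyl of 23 comes from ketone 22 by a reduction under thermodynamic control. Ketone 22 comes from the silyl enol ether 20 by desilylation and protonation at C8. The enol ether is the direct outcome of the cycloaddition and masks C7 as a non-carbonyl while ring A is worked on. All ring-B redox chemistry is done while ring A holds no carbonyl.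

**20 ⇒ 19 ⇒ 18 (C4=C18 and C1–H).** The methylene carbon is attached by carbonyl olefination of the C4 ketone of 19. The C1 carbinol of 19 comes from the ene-dione 18 by reducing the less hindered carbonyl: C1 has a tertiary neighbour, C4 a quaternary one. The order is fixed because the more reactive carbonyl must be consumed before the olefination.

**18 ⇒ 16 + 17 (C5–C6 and C9–C10).** Cutting these two bonds opens ring B into quinone 17 and the 2-silyloxy diene 16. No other cut removes three stereocentres, a ring and both ring-A oxygens at once. The forward reaction needs regio-, endo- and facial control, with the C9 configuration encoded in the geometry of the C8=C9 bond of 16.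

**16 ⇒ 15 ⇒ 13 ⇒ 12 (O–Si, acyl adjustment).** Diene 16 is the kinetic enol silyl ether of methyl ketone 15, whose only enolisable α-position is the acetyl methyl. Ketone 15 comes from ester 12 through the N-methoxy-N-methyl amide 13, which stops the addition at the ketone.

**12 ⇒ 11 ⇒ 9 (C8–C17 and C9–C20).** The tetrasubstituted alkene is traced to ynoate 9 by removing both methyl groups. A syn-carbocupration places C20 and the metal cis, iodinolysis freezes that geometry in 11, and a stereoretentive palladium-catalysed methylation supplies C17. This fixes the chain cis to the future C7, which the cycloaddition needs.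

**9 ⇒ 6 + 7; 6 ⇒ 5 ⇒ 4 ⇒ 1 + 2.** The ynoate is the C-acylation product of alkyne 6 with chloroformate 7. Silyl ether 6 comes from alcohol 5 and ester 4, whose (E)-trisubstituted alkene is an olefination of ketone 1 with phosphonate 2.

## Alternatives that were turned down

**Alternative 1:** The C5–C19 and C4–C18 bonds are cut together, leading back to a 10-H Δ4-3-keto octalone A2 made from an aromatic precursor by Birch-type reduction. In the forward key step a cuprate delivers methyl to C5, and the regiodefined C3–C4 enolate is trapped with a Mannich-type methylenating salt, then quaternised and eliminated to give the α-methylene ketone A1. In its favour, the cis-fused angular methyl from such conjugate additions is dependable, and the methylene is placed through a defined enolate in the same flask. On that point it is stronger than the chosen route, which must tell two similar carbonyls apart (step 11) and olefinate a hindered one (step 12). Against it, A2 must already hold C7, C8 and the quaternary C9 with its chain, so the hardest ring-B centres need a separate, longer sequence with its own source of absolute configuration. A1 also has no oxygen on C2, so the diosphenol would need a late α′-oxidation next to a reactive α-methylene ketone. The chosen strategy brings both ring-A oxygens from 17 and sets C5, C9 and C10 in one catalytic, convergent step.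

**Alternative 2:** Both C5–C10 and C8–C9 are cut, giving an acyclic trienone A4 in which the C9=C10 enone is tied through C1–C4 to the diene terminus C5. The forward key step is a Lewis-acid-promoted intramolecular [4+2] to the octalinone A3, closing both rings and setting C5, C8, C9 and C10. It is stronger in two respects: C8 is set directly by diene geometry (the chosen route needs the separate protonation of step 13), and the tether removes any regiochemical question. Against it, A4 needs three stereodefined alkenes, one a β,β-disubstituted enone that is a poor dienophile, and enantioface control on such an enone with a flexible tether is less well founded than for quinones. Above all, ring A of A3 arrives as a bare C1 ketone: C2 and C3 must still be oxidised, C1 turned into an alkene carbon and C4 methylenated, a long endgame. The chosen adduct 18 already carries an oxygen on each of C1–C4.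

**Alternative 3:** C2 is excised from ring A, leading to a cis-hydrindanone A6 (five-membered ring C1, C3, C4, C5, C10 with the C3 ketone). In the forward key step its C1=C3 silyl enol ether takes up a dihalocarbene and the cyclopropane opens with loss of halide, inserting C2 to give the 2-bromo enone A5. It is stronger in that the C1=C2(X)–C3=O array forms with unambiguous regiochemistry and a heteroatom handle on C2, with no carbonyl differentiation and no transposition. Against it, A6 must carry all five stereocentres, including a cis-hydrindane with both quaternary carbons, so the key step builds no stereochemistry. Enolisation of A6 must also go towards C1 rather than C4, the vinyl bromide to enol exchange is forcing, and C4 still has to be methylenated next to quaternary C5. The chosen strategy instead puts the stereochemical work into the key step.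

Key step: step 10

**Conventions and assumptions.** Clerodane numbering is used for all bicyclic compounds. "Upper face" is the face of ring B that carries C20 and both ring-A bonds (C5–C4, C10–C1); C19, H10 and the C9 side chain are on the lower face.

Assumption: by analogy with its sense towards simple acrylate-type dienophiles, the (R)-diphenylprolinol-derived catalyst is taken to leave the C10-Re/C5-Si face of the bound quinone open; if the adduct proves antipodal, the (S)-catalyst is used and nothing else changes.

Remark: the C1 carbinol centre made in step 11 is left unassigned (no stereo mark in the SMILES), because it is erased in step 15.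

## Route

Step 1
Reactants: 1 hex-5-yn-2-one; 2 trimethyl phosphonoacetate
Product: 4 methyl (2E)-3-methylhept-2-en-6-ynoate, via sodium phosphonate carbanion 3 (not isolated)
Conditions: NaH, THF, 0 °C → rt; chromatographic removal of the minor (2Z)-ester
Reagents that add atoms: none
Why: Horner–Wadsworth–Emmons olefination of a methyl ketone; the stabilised phosphonate anion should favour the (E)-trisubstituted enoate, and the geometric isomers should be separable here or after step 2.

Step 2
Reactants: 4 methyl (2E)-3-methylhept-2-en-6-ynoate
Product: 5 (2E)-3-methylhept-2-en-6-yn-1-ol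
Conditions: DIBAL-H (2.2 equiv), CH2Cl2, −78 °C; Rochelle salt work-up
Reagents that add atoms: none
Why: 1,2-reduction of an enoate to the allylic alcohol; alkene geometry and the terminal alkyne are not affected.

Step 3
Reactants: 5 (2E)-3-methylhept-2-en-6-yn-1-ol
Product: 6 tert-butyldimethyl{[(2E)-3-methylhept-2-en-6-yn-1-yl]oxy}silane
Conditions: TBSCl, imidazole, CH2Cl2, 0 °C → rt
Reagents that add atoms: tert-butyldimethylsilyl chloride, CC(C)(C)[Si](C)(C)Cl
Why: Routine silylation of a primary alcohol; the ether masks C15–OH until step 15.

Step 4
Reactants: 6 tert-butyldimethyl{[(2E)-3-methylhept-2-en-6-yn-1-yl]oxy}silane; 7 methyl chloroformate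
Product: 9 methyl (6E)-8-[(tert-butyldimethylsilyl)oxy]-6-methyloct-6-en-2-ynoate, via lithium acetylide 8 (not isolated)
Conditions: n-BuLi, THF, −78 °C; then 7, −78 → 0 °C
Reagents that add atoms: none
Why: Deprotonation of the terminal alkyne and C-acylation of the acetylide give the ynoate that activates the triple bond for conjugate addition.

Step 5
Reactants: 9 methyl (6E)-8-[(tert-butyldimethylsilyl)oxy]-6-methyloct-6-en-2-ynoate
Product: 11 methyl (2E,6E)-8-[(tert-butyldimethylsilyl)oxy]-2-iodo-3,6-dimethylocta-2,6-dienoate, via lithium alkenylcuprate 10 (not isolated)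
Conditions: Me2CuLi (from MeLi and CuI), THF, −78 °C; then I2 in THF, −78 °C; aq. Na2S2O3
Reagents that add atoms: lithium dimethylcuprate, [Li+].C[Cu-]C; iodine, II
Why: Syn-carbocupration of the ynoate puts the new methyl (C20) and copper cis, leaving the chain cis to the ester. Iodinolysis at −78 °C with retention fixes this geometry before the alkenylcopper can equilibrate through an allenolate.

Step 6
Reactants: 11 methyl (2E,6E)-8-[(tert-butyldimethylsilyl)oxy]-2-iodo-3,6-dimethylocta-2,6-dienoate
Product: 12 methyl (2Z,6E)-8-[(tert-butyldimethylsilyl)oxy]-2,3,6-trimethylocta-2,6-dienoate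
Conditions: MeZnCl, Pd(PPh3)4 (5 mol%), THF, rt → 50 °C
Reagents that add atoms: methylzinc chloride, C[Zn]Cl
Why: Negishi coupling of an α-iodo enoate proceeds with retention at the alkenyl carbon and supplies C17 cis to C20.

Step 7
Reactants: 12 methyl (2Z,6E)-8-[(tert-butyldimethylsilyl)oxy]-2,3,6-trimethylocta-2,6-dienoate
Product: 13 (2Z,6E)-8-[(tert-butyldimethylsilyl)oxy]-N-methoxy-N,2,3,6-tetramethylocta-2,6-dienamide
Conditions: MeNH(OMe)·HCl, i-PrMgCl, THF, −20 °C → rt
Reagents that add atoms: N,O-dimethylhydroxylamine hydrochloride, CNOC.Cl
Why: Aminolysis of the ester by the magnesium amide gives the Weinreb amide under basic conditions that leave the silyl ether and both alkene geometries alone.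

Step 8
Reactants: 13 (2Z,6E)-8-[(tert-butyldimethylsilyl)oxy]-N-methoxy-N,2,3,6-tetramethylocta-2,6-dienamide
Product: 15 (3Z,7E)-9-[(tert-butyldimethylsilyl)oxy]-3,4,7-trimethylnona-3,7-dien-2-one, via lithium hemiaminal chelate 14 (not isolated)
Conditions: MeLi, THF, −78 → 0 °C; aq. NH4Cl
Reagents that add atoms: methyllithium, [Li]C
Why: Weinreb ketone synthesis; the chelated tetrahedral adduct survives until work-up, so addition stops at the methyl ketone, and conjugate addition to the β,β-disubstituted enone carbon is not expected.

Step 9
Reactants: 15 (3Z,7E)-9-[(tert-butyldimethylsilyl)oxy]-3,4,7-trimethylnona-3,7-dien-2-one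
Product: 16 (3Z,7E)-2,9-bis[(tert-butyldimethylsilyl)oxy]-3,4,7-trimethylnona-1,3,7-triene
Conditions: TBSOTf, Et3N, CH2Cl2, −78 → 0 °C; filtration through Et3N-deactivated silica
Reagents that add atoms: tert-butyldimethylsilyl trifluoromethanesulfonate, CC(C)(C)[Si](C)(C)OS(=O)(=O)C(F)(F)F
Why: Soft enolisation of the acetyl methyl, the only α-position bearing hydrogen, gives the cross-conjugated 2-silyloxy diene without touching the C3=C4 geometry; this is the standard way to make 2-silyloxy-1,3-dienes from methyl enones.

Step 10
Reactants: 16 (3Z,7E)-2,9-bis[(tert-butyldimethylsilyl)oxy]-3,4,7-trimethylnona-1,3,7-triene; 17 2,3-dimethoxy-5-methyl-1,4-benzoquinone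
Product: 18 cis-fused ene-dione adduct (2,3-dimethoxy-18-norcleroda-2,7,13E-triene-1,4-dione with 7-OTBS and 15-OTBS; H10 and C19 on the lower face, C20 on the upper face)
Conditions: (R)-B-(o-tolyl)oxazaborolidinium triflimide [from (R)-α,α-diphenylprolinol, tri-o-tolylboroxine and Tf2NH, oxazaborolidine in slight excess] (20 mol%), CH2Cl2, −78 → −40 °C, strictly anhydrous
Reagents that add atoms: none
Why: The cationic boron Lewis acid binds the C1 carbonyl of 17, the only one with a neighbouring vinylic C–H and the more basic one because it is conjugated to the C5 methyl; this lowers the LUMO of the C5=C10 bond, while the doubly methoxylated C2=C3 bond stays inert. A concerted but asynchronous [4+2] cycloaddition follows, in which the silyloxy-polarised terminus C6 of 16 bonds first to the β-carbon C5 and the disubstituted terminus C9 closes on C10. The closest known reaction type is the oxazaborolidinium-catalysed enantioselective Diels–Alder reaction of unsymmetrical benzoquinones with 2-silyloxy dienes, applied here to a more substituted diene. Ring B closes in the cycloaddition itself, as a six-membered ring formed suprafacially on both partners from C6–C9 and C5/C10, which makes the fusion cis (C19 and H10 on one face). Regiochemistry is secured twice: electronically by the para rule relative to the catalyst-bound carbonyl, and sterically because this orientation avoids joining the two fully substituted carbons C5 and C9. C9 is set relative to C5 and C10 by the endo transition state together with the (3Z) geometry of 16, so the outside methyl (C20) ends syn to ring A and the inside chain anti to it. The absolute configuration of C5, C9 and C10 is controlled by the catalyst, which shields one face of the bound quinone so that the diene adds to the C10-Re/C5-Si face. The product keeps C7 as a fully substituted silyl enol ether, which serves as a masked ketone during steps 11 and 12.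

Step 11
Reactants: 18 cis-fused ene-dione adduct
Product: 19 C1 carbinol (1-hydroxy-2,3-dimethoxy-18-norcleroda-2,7,13E-trien-4-one, 7,15-bis-TBS; C1 epimers carried together)
Conditions: DIBAL-H (1.1 equiv), toluene/CH2Cl2, −78 °C; Rochelle salt work-up
Reagents that add atoms: none
Why: Both ring-A carbonyls are electronically equivalent vinylogous esters, so sterics decide: C1 has the tertiary C10 as neighbour, C4 the quaternary C5, and 1,2-reduction should take place at C1. The conditions are non-basic and cold, so the epimerisable H10 and the silyl enol ether are not at risk.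

Step 12
Reactants: 19 C1 carbinol
Product: 20 4(18)-methylene dienyl bis-ether (1-hydroxy-2,3-dimethoxycleroda-2,4(18),7,13E-tetraene, 7,15-bis-TBS)
Conditions: Cp2TiMe2 (3.5 equiv), toluene/THF, 65 °C, dark; filtration through basic alumina
Reagents that add atoms: dimethyltitanocene, C[Ti](C)(C1C=CC=C1)C1C=CC=C1
Why: Petasis methylenation: the small, oxophilic titanium methylidene olefinates hindered and ester-like carbonyls that resist phosphorus ylides, and C4 is non-enolisable. One extra equivalent is consumed by the free hydroxyl, and the neutral conditions spare the acid-labile product.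

Step 13
Reactants: 20 4(18)-methylene dienyl bis-ether
Product: 22 7-ketone (1-hydroxy-2,3-dimethoxy-15-OTBS-cleroda-2,4(18),13E-trien-7-one; H8 on the lower face, C17 on the upper face), via tetrabutylammonium enolate 21 (not isolated)
Conditions: TBAF (1.1 equiv), THF, −78 → −40 °C; then aq. NH4Cl
Reagents that add atoms: none
Why: Fluoride cleaves the enol silyl ether far faster than the primary alkyl silyl ether because an enolate is the leaving group. The enolate is protonated at C8 along the axial direction from the lower face, away from axial C20, giving the equatorial C17 that is also the thermodynamic epimer; any epimer mixture can be equilibrated with mild base.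

Step 14
Reactants: 22 7-ketone
Product: 23 1,7-diol with the 7-hydroxyl on the lower face (equatorial), 15-OTBS, ring A unchanged
Conditions: SmI2 (4 equiv), THF, H2O, Et3N, 0 °C
Reagents that add atoms: none
Why: Single-electron reduction through the ketyl gives the thermodynamically preferred equatorial alcohol, as dissolving-metal reductions do, whereas hydride would enter from the open lower face and give the axial epimer because axial C20 and C4 block the upper face. Ring A holds no carbonyl at this stage and the electron-rich dienyl ether is not reduced.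

Step 15
Reactants: 23 1,7-diol
Product: 25 7,15-dihydroxy-2-methoxycleroda-1,4(18),13E-trien-3-one, via dienone silyl ether 24 (not isolated)
Conditions: 48% aq. HF, MeCN, 0 °C → rt
Reagents that add atoms: water, O
Why: Reductive 1,3-carbonyl transposition of the Stork–Danheiser type: the C1 carbinol ionises to a pentadienyl cation stabilised by the C3 methoxy group, water adds at C3 and methanol is lost, leaving the C3 ketone, the C1=C2 bond and the C2 methoxy group. This vinylogous ketal-type ionisation should be faster than C-protonation of the dienyl ether, which would lead to the regioisomeric enone. The same mild acid–fluoride medium removes the primary silyl group without ionising the allylic alcohol.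

Step 16
Reactants: 25 7,15-dihydroxy-2-methoxycleroda-1,4(18),13E-trien-3-one
Product: 26 7-hydroxy-2-methoxy-3-oxocleroda-1,4(18),13E-trien-15-al
Conditions: activated MnO2, CH2Cl2, rt
Reagents that add atoms: none
Why: MnO2 oxidises only the allylic primary alcohol and leaves the saturated secondary 7-hydroxyl; the (E)-geometry is retained.

Step 17
Reactants: 26 7-hydroxy-2-methoxy-3-oxocleroda-1,4(18),13E-trien-15-al
Product: 27 7-acetoxy-2-methoxy-3-oxocleroda-1,4(18),13E-trien-15-al
Conditions: Ac2O, DMAP (cat.), pyridine, CH2Cl2, 0 °C → rt
Reagents that add atoms: acetic anhydride, CC(=O)OC(C)=O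
Why: DMAP-catalysed acetylation of the only remaining hydroxyl, which is equatorial and accessible.

Step 18
Reactants: 27 7-acetoxy-2-methoxy-3-oxocleroda-1,4(18),13E-trien-15-al
Product: 28 7-acetoxy-2-methoxy-3-oxocleroda-1,4(18),13E-trien-15-oic acid
Conditions: NaClO2, NaH2PO4, 2-methyl-2-butene, t-BuOH/H2O, rt
Reagents that add atoms: sodium chlorite, [Na+].[O-]Cl=O
Why: Pinnick oxidation converts the enal into the enoic acid without moving the double bond; the scavenger removes hypochlorite, and the buffered medium spares the acetate and the electron-poor enol ether.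

Step 19
Reactants: 28 7-acetoxy-2-methoxy-3-oxocleroda-1,4(18),13E-trien-15-oic acid
Product: 30 (5S,7S,8S,9R,10R)-7-acetoxy-2-hydroxy-3-oxocleroda-1,4(18),13E-trien-15-oic acid (CNP0192653.1), via dichloroboryl chelate 29 (not isolated)
Conditions: BCl3 (4 equiv), CH2Cl2, −78 → −20 °C; aq. NaHCO3 quench, then extraction at pH 3
Reagents that add atoms: none
Why: Chelation-assisted O-demethylation: boron bridges the C3 carbonyl and the C2 methoxy oxygen, and chloride removes the methyl group, the usual selectivity for methyl ethers flanking a carbonyl. Unchelated esters are left at low temperature, and the excess reagent is taken up by the carboxylic acid and released on work-up.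

## Compound list

1 | hex-5-yn-2-one | CC(=O)CCC#C | starting material
2 | trimethyl phosphonoacetate | COC(=O)CP(=O)(OC)OC | starting material
3 | sodium salt of the trimethyl phosphonoacetate carbanion | [Na+].COC(=O)[CH-]P(=O)(OC)OC | intermediate (not isolated)
4 | methyl (2E)-3-methylhept-2-en-6-ynoate | C#CCC/C(C)=C/C(=O)OC | intermediate
5 | (2E)-3-methylhept-2-en-6-yn-1-ol | C#CCC/C(C)=C/CO | intermediate
6 | tert-butyldimethyl{[(2E)-3-methylhept-2-en-6-yn-1-yl]oxy}silane | C#CCC/C(C)=C/CO[Si](C)(C)C(C)(C)C | intermediate
7 | methyl chloroformate | COC(Cl)=O | starting material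
8 | lithium acetylide of 6 | [Li]C#CCC/C(C)=C/CO[Si](C)(C)C(C)(C)C | intermediate (not isolated)
9 | methyl (6E)-8-[(tert-butyldimethylsilyl)oxy]-6-methyloct-6-en-2-ynoate | COC(=O)C#CCC/C(C)=C/CO[Si](C)(C)C(C)(C)C | intermediate
10 | lithium alkenyl(methyl)cuprate from syn-addition to 9 (Cu cis to the new methyl) | [Li+].COC(=O)/C([Cu-]C)=C(/C)CC/C(C)=C/CO[Si](C)(C)C(C)(C)C | intermediate (not isolated)
11 | methyl (2E,6E)-8-[(tert-butyldimethylsilyl)oxy]-2-iodo-3,6-dimethylocta-2,6-dienoate | COC(=O)/C(I)=C(/C)CC/C(C)=C/CO[Si](C)(C)C(C)(C)C | intermediate
12 | methyl (2Z,6E)-8-[(tert-butyldimethylsilyl)oxy]-2,3,6-trimethylocta-2,6-dienoate | COC(=O)/C(C)=C(/C)CC/C(C)=C/CO[Si](C)(C)C(C)(C)C | intermediate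
13 | (2Z,6E)-8-[(tert-butyldimethylsilyl)oxy]-N-methoxy-N,2,3,6-tetramethylocta-2,6-dienamide | CON(C)C(=O)/C(C)=C(/C)CC/C(C)=C/CO[Si](C)(C)C(C)(C)C | intermediate
14 | lithium chelate of the tetrahedral adduct of MeLi with 13 | CON(C)C(C)(O[Li])/C(C)=C(/C)CC/C(C)=C/CO[Si](C)(C)C(C)(C)C | intermediate (not isolated)
15 | (3Z,7E)-9-[(tert-butyldimethylsilyl)oxy]-3,4,7-trimethylnona-3,7-dien-2-one | CC(=O)/C(C)=C(/C)CC/C(C)=C/CO[Si](C)(C)C(C)(C)C | intermediate
16 | (3Z,7E)-2,9-bis[(tert-butyldimethylsilyl)oxy]-3,4,7-trimethylnona-1,3,7-triene | C=C(O[Si](C)(C)C(C)(C)C)/C(C)=C(/C)CC/C(C)=C/CO[Si](C)(C)C(C)(C)C | intermediate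
17 | 2,3-dimethoxy-5-methyl-1,4-benzoquinone | COC1=C(OC)C(=O)C(C)=CC1=O | starting material
18 | cis-fused ene-dione adduct, 7-OTBS enol ether, 15-OTBS (H10/C19 cis, C20 trans to C19) | O=C1C(OC)=C(OC)C(=O)[C@@H]2[C@@](C)(CC/C(C)=C/CO[Si](C)(C)C(C)(C)C)C(C)=C(O[Si](C)(C)C(C)(C)C)C[C@]12C | intermediate
19 | C1 carbinol of 18 (C4 ketone kept; C1 unassigned) | O=C1C(OC)=C(OC)C(O)[C@@H]2[C@@](C)(CC/C(C)=C/CO[Si](C)(C)C(C)(C)C)C(C)=C(O[Si](C)(C)C(C)(C)C)C[C@]12C | intermediate
20 | 1-hydroxy-2,3-dimethoxycleroda-2,4(18),7,13E-tetraene 7,15-bis-TBS ether | C=C1C(OC)=C(OC)C(O)[C@@H]2[C@@](C)(CC/C(C)=C/CO[Si](C)(C)C(C)(C)C)C(C)=C(O[Si](C)(C)C(C)(C)C)C[C@]12C | intermediate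
21 | tetrabutylammonium C7 enolate of 22 | CCCC[N+](CCCC)(CCCC)CCCC.C=C1C(OC)=C(OC)C(O)[C@@H]2[C@@](C)(CC/C(C)=C/CO[Si](C)(C)C(C)(C)C)C(C)=C([O-])C[C@]12C | intermediate (not isolated)
22 | 7-ketone, C17 upper face (cis to C20), 15-OTBS | C=C1C(OC)=C(OC)C(O)[C@@H]2[C@@](C)(CC/C(C)=C/CO[Si](C)(C)C(C)(C)C)[C@H](C)C(=O)C[C@]12C | intermediate
23 | 1,7-diol, 7-OH lower face (equatorial), 15-OTBS | C=C1C(OC)=C(OC)C(O)[C@@H]2[C@@](C)(CC/C(C)=C/CO[Si](C)(C)C(C)(C)C)[C@H](C)[C@@H](O)C[C@]12C | intermediate
24 | 7-hydroxy-2-methoxy-15-OTBS-cleroda-1,4(18),13E-trien-3-one | C=C1C(=O)C(OC)=C[C@@H]2[C@@](C)(CC/C(C)=C/CO[Si](C)(C)C(C)(C)C)[C@H](C)[C@@H](O)C[C@]12C | intermediate (not isolated)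
25 | 7,15-dihydroxy-2-methoxycleroda-1,4(18),13E-trien-3-one | C=C1C(=O)C(OC)=C[C@@H]2[C@@](C)(CC/C(C)=C/CO)[C@H](C)[C@@H](O)C[C@]12C | intermediate
26 | 7-hydroxy-2-methoxy-3-oxocleroda-1,4(18),13E-trien-15-al | C=C1C(=O)C(OC)=C[C@@H]2[C@@](C)(CC/C(C)=C/C=O)[C@H](C)[C@@H](O)C[C@]12C | intermediate
27 | 7-acetoxy-2-methoxy-3-oxocleroda-1,4(18),13E-trien-15-al | C=C1C(=O)C(OC)=C[C@@H]2[C@@](C)(CC/C(C)=C/C=O)[C@H](C)[C@@H](OC(C)=O)C[C@]12C | intermediate
28 | 7-acetoxy-2-methoxy-3-oxocleroda-1,4(18),13E-trien-15-oic acid | C=C1C(=O)C(OC)=C[C@@H]2[C@@](C)(CC/C(C)=C/C(=O)O)[C@H](C)[C@@H](OC(C)=O)C[C@]12C | intermediate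
29 | O2-dichloroboryl chelate of the diosphenol | C=C1C(=O)C(OB(Cl)Cl)=C[C@@H]2[C@@](C)(CC/C(C)=C/C(=O)O)[C@H](C)[C@@H](OC(C)=O)C[C@]12C | intermediate (not isolated)
30 | (5S,7S,8S,9R,10R)-7-acetoxy-2-hydroxy-3-oxocleroda-1,4(18),13E-trien-15-oic acid | C=C1C(=O)C(O)=C[C@@H]2[C@@](C)(CC/C(C)=C/C(=O)O)[C@H](C)[C@@H](OC(C)=O)C[C@]12C | target

## Step count and least certain steps

Total step count: 19. Longest linear sequence: 19 steps (1 → 30); quinone 17 is bought and enters at step 10.

**Step 10 (key step).** The s-cis conformer of the tetrasubstituted (Z)-diene is strained, so cycloaddition may be slow enough for protodesilylation of the dienol ether to compete. A stepwise Mukaiyama–Michael course could also loosen the C9 relationship, and the bulky diene may lower face discrimination by the catalyst. Fallback: starting from 16 and 17, run the cycloaddition without Lewis acid under high pressure (about 12 kbar, CH2Cl2, rt). This should keep the endo and regiochemical preferences but gives racemic 18, whose enantiomers are then separated by preparative chromatography on a chiral stationary phase. The route resumes at 18 and no new compound arises (F0).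

**Step 11.** Discrimination between the two electronically equal ring-A carbonyls rests on sterics only, so reduction at C4 or over-reduction may compete. Fallback from 18: reduce both carbonyls with excess DIBAL-H to the 1,4-diol F1. Silylate the less hindered C1 carbinol selectively (TESCl, imidazole, −40 °C) to the mono-TES ether F2. Oxidise the remaining neopentylic allylic C4 carbinol with MnO2 to the C1-OTES 4-ketone F3, and methylenate it as in step 12 to the C1-OTES methylene compound F4. Under the fluoride conditions of step 13 (2.2 equiv, −78 → 0 °C) both the enol silyl and the triethylsilyl group are lost, and the route is rejoined at 22.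

**Step 12.** The [2+2] of the titanium methylidene with a hindered, deactivated carbonyl may be slow, the free hydroxyl consumes reagent, and the product can ionise at C1 on acidic supports. Fallback from 19: Peterson olefination. TMSCH2Li with CeCl3 (THF, −78 → 0 °C) adds 1,2 to the non-enolisable C4 ketone to give the β-hydroxysilane F5. KH in THF then induces syn-elimination under basic conditions, where the C1 alkoxide cannot ionise, and the route is rejoined at 20.

**Step 14.** Thermodynamic control of the ketyl reduction may be incomplete, leaving the axial 7-epimer, and the ketyl could cyclise onto the chain alkene. Fallback from 22: reduce deliberately from the open face with L-Selectride (THF, −78 °C) to the axial alcohol F6 (7-epi-23). Carry it through the conditions of steps 15 and 16 to the 7-epi-diol F7 (7-epi-25) and the 7-epi-hydroxy enal F8 (7-epi-26). Mitsunobu reaction with acetic acid (PPh3, DIAD, toluene) then inverts C7 and installs the acetate in one operation, rejoining the route at 27. The axial hydroxyl of F7 and F8 lies over C18, so these two are kept neutral and processed quickly to avoid reversible oxa-Michael closure.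

**Step 19.** The Lewis acid or the HCl it releases may cleave the C7 acetate or add across the exocyclic enone, and the liberated diosphenol is air-sensitive. Fallback from 26: hydrolyse the methyl enol ether before the acetate is in place (2 M aq. HCl, THF, 45 °C) to the diosphenol hydroxy enal F9. Acetylate both hydroxyls (Ac2O, pyridine, DMAP) to the bis-acetate F10, and oxidise under the conditions of step 18 to the bis-acetate acid F11. The enol acetate, far more labile than the secondary acetate, is then removed selectively (NaHCO3, MeOH, 0 °C), arriving at 30.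

## Further compounds

F0 | step 10 | none | none
F1 | step 11 | 1,4-diol from exhaustive reduction of 18 (C1, C4 unassigned) | OC1C(OC)=C(OC)C(O)[C@@H]2[C@@](C)(CC/C(C)=C/CO[Si](C)(C)C(C)(C)C)C(C)=C(O[Si](C)(C)C(C)(C)C)C[C@]12C
F2 | step 11 | C1 mono-triethylsilyl ether of F1 | OC1C(OC)=C(OC)C(O[Si](CC)(CC)CC)[C@@H]2[C@@](C)(CC/C(C)=C/CO[Si](C)(C)C(C)(C)C)C(C)=C(O[Si](C)(C)C(C)(C)C)C[C@]12C
F3 | step 11 | C1-OTES 4-ketone | O=C1C(OC)=C(OC)C(O[Si](CC)(CC)CC)[C@@H]2[C@@](C)(CC/C(C)=C/CO[Si](C)(C)C(C)(C)C)C(C)=C(O[Si](C)(C)C(C)(C)C)C[C@]12C
F4 | step 11 | C1-OTES 4(18)-methylene compound | C=C1C(OC)=C(OC)C(O[Si](CC)(CC)CC)[C@@H]2[C@@](C)(CC/C(C)=C/CO[Si](C)(C)C(C)(C)C)C(C)=C(O[Si](C)(C)C(C)(C)C)C[C@]12C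
F5 | step 12 | C4 β-hydroxysilane (4-hydroxy-4-trimethylsilylmethyl; C4 unassigned) | C[Si](C)(C)CC1(O)C(OC)=C(OC)C(O)[C@@H]2[C@@](C)(CC/C(C)=C/CO[Si](C)(C)C(C)(C)C)C(C)=C(O[Si](C)(C)C(C)(C)C)C[C@]12C
F6 | step 14 | 7-epi-23 (axial 7-OH, upper face) | C=C1C(OC)=C(OC)C(O)[C@@H]2[C@@](C)(CC/C(C)=C/CO[Si](C)(C)C(C)(C)C)[C@H](C)[C@H](O)C[C@]12C
F7 | step 14 | 7-epi-25 | C=C1C(=O)C(OC)=C[C@@H]2[C@@](C)(CC/C(C)=C/CO)[C@H](C)[C@H](O)C[C@]12C
F8 | step 14 | 7-epi-26 | C=C1C(=O)C(OC)=C[C@@H]2[C@@](C)(CC/C(C)=C/C=O)[C@H](C)[C@H](O)C[C@]12C
F9 | step 19 | 2,7-dihydroxy-3-oxocleroda-1,4(18),13E-trien-15-al | C=C1C(=O)C(O)=C[C@@H]2[C@@](C)(CC/C(C)=C/C=O)[C@H](C)[C@@H](O)C[C@]12C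
F10 | step 19 | 2,7-diacetoxy-3-oxocleroda-1,4(18),13E-trien-15-al | C=C1C(=O)C(OC(C)=O)=C[C@@H]2[C@@](C)(CC/C(C)=C/C=O)[C@H](C)[C@@H](OC(C)=O)C[C@]12C
F11 | step 19 | 2,7-diacetoxy-3-oxocleroda-1,4(18),13E-trien-15-oic acid | C=C1C(=O)C(OC(C)=O)=C[C@@H]2[C@@](C)(CC/C(C)=C/C(=O)O)[C@H](C)[C@@H](OC(C)=O)C[C@]12C
A1 | alternative 1 | cis-fused 5-methyl-4-methylene-3-ketone (7-OTBS, tert-butyl ester chain) | C=C1C(=O)CC[C@@H]2[C@@](C)(CC/C(C)=C/C(=O)OC(C)(C)C)[C@H](C)[C@@H](O[Si](C)(C)C(C)(C)C)C[C@]12C
A2 | alternative 1 | 10-H Δ4-3-keto octalone precursor | O=C1CC[C@@H]2[C@@](C)(CC/C(C)=C/C(=O)OC(C)(C)C)[C@H](C)[C@@H](O[Si](C)(C)C(C)(C)C)CC2=C1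
A3 | alternative 2 | cis-fused octalin-1-one 7-silyl enol ether | C1CCC(=O)[C@@H]2[C@@](C)(CC/C(C)=C/C(=O)OC)[C@H](C)C(O[Si](C)(C)C(C)(C)C)=C[C@]12C
A4 | alternative 2 | acyclic trienone precursor | C/C=C(\O[Si](C)(C)C(C)(C)C)/C=C(\C)CCCC(=O)/C=C(\C)CC/C(C)=C/C(=O)OC
A5 | alternative 3 | 2-bromo cis-octal-1-en-3-one | C1C(=O)C(Br)=C[C@@H]2[C@@](C)(CC/C(C)=C/C(=O)OC)[C@H](C)[C@@H](O[Si](C)(C)C(C)(C)C)C[C@]12C
A6 | alternative 3 | cis-hydrindan-3-one precursor | C1C(=O)C[C@@H]2[C@@](C)(CC/C(C)=C/C(=O)OC)[C@H](C)[C@@H](O[Si](C)(C)C(C)(C)C)C[C@]12C
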